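A small charge of electrophile, 0.020 M, took up nucleophile fed in over 6.0 d, and each turnover freed an acid able to bind a further nucleophile.

- spring: electrophile 0.020 M; nucleophile 1.00 equiv (fed, over 6.0 d); time 10 d; the fed solution adds 0.50 times the starting volume
- autumn: electrophile 0.020 M; nucleophile 2.00 equiv (fed, over 6.0 d); time 10 d; the fed solution adds 0.50 times the starting volume

- part of the electrophile that has reacted at the end, spring
- part of the electrophile that has reacted at the end, autumn
- what raising the equivalents of nucleophile from its lowest to its highest value here does to the part of the electrophile that has reacted (changes below 5 percentage points count as none) (it falls / it rises / no change)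

- charges are per starting volume, the dose included; the dosed solution carries all of it
- run time (spring): 10 d

    electrophile + nucleophile → acid set free + target (k1 = 0.0070 /M/s)
    nucleophile + acid set free ⇌ protonated nucleophile, settled at all times (K2 = 1.0 × 10⁵ /M)
    target → over-reaction product (k3 = 2.8 × 10⁻⁷ /s)
    nucleophile ⇌ dormant form (K4 = 14, k4 = 1.2 × 10⁻⁴ /s)

I spent two nucleophiles per turnover, one in the target and one on the acid, because 1.0 × 10⁵ /M times the electrophile charge is 2000, far above one. In spring, 1.00 equiv then allowed 50.0 % of the electrophile to react; this fraction, the equivalents over two, is the acid ceiling. In autumn, 2.00 equiv put the ceiling at 100 %. Since the half-life of electrophile by step 1 with whole charges, 0.057 d, is shorter than the run of 10 d, I expected spring to reach its ceiling, and I held the autumn ceiling as an upper bound, with no figure for the tail.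

The forecast gave 52 % for spring and 88 % for autumn, and its answer on raising the equivalents was: it rises. It started from the same step as mine: “Each turnover frees acid that locks up a second nucleophile”. Its autumn figure lies below my bound.

The simulation gave 51.0 % for spring and 87.0 % for autumn, a change of 36 percentage points, and its answer on raising the equivalents was: it rises. Spring ended 1 point above its ceiling, with the unbound nucleophile, its limiting reagent, down to 0.35 % of its charge against 49 % for the unbound electrophile. Autumn ended 13 points below its ceiling.

The neighbouring flask was autumn's with 0.800 equiv of nucleophile. Its acid ceiling is 40.0 %. At 10 d it had reacted 42.1 %, which left 58 % of the electrophile, and the unbound nucleophile stood at 0.32 % of its charge.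

All constants are those of an exercise; the rest is arithmetic.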